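## Structural features

The target is a 2,6-diaryl-3,7-dioxabicyclo[3.3.0]octane. Two tetrahydrofuran rings, ring A (C1, C2, O3, C4, C5) and ring B (C5, C6, O7, C8, C1), are cis-fused along C1–C5; this numbering is used for every intermediate below. C2 carries a 4-hydroxy-3-methoxyphenyl group (ArA) and C6 a 3-hydroxy-4,5-dimethoxyphenyl group (ArB), both on the convex face, and the configuration is (1R,2S,5R,6S). The four stereocentres form one unbroken chain C2–C1–C5–C6, so each stands next to another. The core would be C2-symmetric with equal aryl groups, but they differ and only ArA has a para hydroxyl, so dimerising one phenylpropanoid is not an option and ArB cannot form a quinone methide. The fragile points are the benzylic ether bonds C2–O3 and C6–O7, which ionise in acid (epimerising C2 or C6) and are cleaved by hydrogenolysis, and the two oxidisable phenols. The real difficulty is joining two different aryl-C3 units through C1–C5 with control of the relative and absolute configuration. The feature exploited is that C2 and C6 stand 1,4 to each other across C1–C5 and are both at the oxidation level of a benzylic cation: a cyclobutane C1–C2–C6–C5 with a sacrificial C2–C6 bond holds the two units together, and oxidative loss of that bond lets O3 and O7 close rings A and B.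

## Logic of the disconnections

From 12 to 11: the two phenolic O–H bonds are replaced by O–Si bonds. The last skeletal step is an oxidation that free phenols would not survive. Nothing is gained in skeleton, but the end game becomes one fluoride treatment. The forward step must leave the benzylic ethers and C2/C6 alone.

From 11 to 10: C2–O3 and C6–O7 are cut and C2 is joined to C6. Both ether carbons are benzylic to electron-rich rings, so they can be reached from cations, and a strained C2–C6 bond is a stored form of that pair of cations. Two rings and two stereocentres leave the problem; what remains is a cyclobutane whose only lasting information is the trans relation and absolute sense of C1 and C5. The forward step must break C2–C6 and no other bond, O3 and O7 must capture the benzylic positions before C1–C5 can break, and each aryl group must end up exo.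

From 10 to 8 (through 9): the C8 alcohol is traced to a methyl ester and O3–H to a silyl ether. The ester makes one alkene an acceptor that a chiral Lewis acid can hold, and the bulky silyl group keeps O3 from competing for that Lewis acid. The forward demand is a reduction and an alkyl silyl ether cleavage that spare the two aryl silyl ethers.

From 8 to 2 and 7: C1–C5 and C2–C6 are cut, the retron of a [2+2] cycloaddition. The halves are flat, achiral aryl-propene units, one per aryl group, and all four stereocentres arise in one catalytic step. The forward step needs head-to-head orientation, cross- over homo-coupling, a trans C1/C5 relation and one enantiomer. Rotation in the intermediate diradical can only adjust C2 and C6; the C1/C5 relation is fixed when C1–C5 forms, so it must come from that bond formation and from reversal of the mismatched diradical.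

From 2 to 1: one O–Si bond is cut. A free phenol would protonate the Lewis acid; the forward step is a routine silylation.

From 7 to 3 and 4: the two O–Si bonds of 7 lead to 6, the C4 oxidation level leads to 5, and the C5=C6 double bond of 5 is cut to 3 and 4. The phenol is carried unprotected so that both hydroxyls are silylated in one operation. The forward steps need an (E)-selective olefination that tolerates a phenol and a clean 1,2-reduction.

## Other disconnections considered

Alternative 1: The cut is at C5–C6 and C1–C2; a four-carbon lactone supplies C8, C1, C5 and C4, and the aryl-bearing carbons are attached one after the other. In the forward step the lithium derivative of dithiane A3 would add to C5 of the menthyloxy butenolide A2 anti to the acetal substituent, and the lactone enolate would be trapped at C1 by aldehyde A4, trans to the new C5 substituent, to give A1.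
- In favour: conjugate addition–aldol on a γ-alkoxybutenolide is an established entry to lignans. C5 and C1 are set in a rigid five-membered ring by a cheap auxiliary. The aryl groups enter as separate reagents, so homo-coupling is impossible.
- Against: C6 arrives as a masked ketone and C2 as a carbinol of uncontrolled configuration. Dithiane hydrolysis, hydride reduction and an acid-mediated double ring closure through benzylic cations must follow. The benzyl ethers of A1 would have to be removed by hydrogenolysis next to two benzylic ether bonds.
- Comparison: on precedent and on security of C1/C5 this alternative is the better plan. On step count the two are equal (seven to eight steps). The chosen plan forms all four stereocentres in one catalytic step and spends no auxiliary or sulfur reagent, but rests on two less secure steps. This chemistry, with silyl in place of benzyl ethers, is therefore kept as the fallback for step 7.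

Alternative 2: The cut is at C1–C8 and C6–O7; ring B is taken apart into the cyclopropane-fused lactone A6 and formaldehyde A7. ArA is absent from the key-step product A5 and must be added to the lactone carbonyl C2 later. In the forward step a Lewis acid on the carbonyl would open the C1–C6 cyclopropane bond to a benzylic cation and a lactone enolate; the enolate would add to A7 (C1–C8) and the alkoxide would close on C6.
- In favour: A6 could be reached from 6 by a carbene-based intramolecular cyclopropanation under catalyst control. C5 is then fixed and directs C1 and C6. It is the equal or better of the chosen plan in chemoselectivity, because the aryl groups enter at different stages and no bond has to be sacrificed.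
- Against: a cyclopropane with a single ester-type acceptor is a weak donor–acceptor system; the formal [3+2] reaction with aldehydes is secure mainly for geminal diesters, and monomeric A7 is awkward. Diazo chemistry is needed on scale. Aryl-metal addition to A5 followed by silane reduction of the hemiketal would deliver hydride from the convex face and place ArA endo at C2, the wrong epimer, and acid equilibration does not clearly favour the exo isomer.
- Comparison: both plans capture a benzylic cation at C6 with O7. This one is longer (about eleven steps) and weaker at C2.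

Alternative 3: The cut is C1–C5 alone, inside the bis-lactone A8, which is traced to the eight-membered diolide A9, formally the head-to-tail cyclic dimer of two different 3-aryl-3-hydroxypropanoic acid units. In the forward step double deprotonation at C1 and C5 and one-electron oxidation with CuCl2 (divalent copper) or at an anode would join C1 to C5 across the ring and close both lactones at once.
- In favour: it is the most direct construction of the central bond, with no sacrificial bond. C2 and C6 would be set first by dependable asymmetric carbonyl reduction and kept to the end; on this point it is the better plan. Cis fusion is enforced by the transannular geometry.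
- Against: each enolate of A9 has an acyloxy leaving group on its β-carbon (O3 on C2, O7 on C6), so E1cB opening to cinnamates should outrun the coupling. The unsymmetrical medium ring needs ordered esterification and a difficult lactonisation. After coupling, both lactone carbonyls (C4, C8) must still be reduced to CH2.
- Comparison: a dozen steps or more, and the key intermediate is likely to be unstable to its own reaction conditions. The chosen plan avoids enolates with β-leaving groups.

Key step: step 5

Assumption: 1 and 4 are catalogue compounds, and the (S)-prolinol-derived oxazaborolidine is assumed to shield the Re face of C1 in bound 2; if it shields the Si face, the (R)-antipode is used.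

Step 1
Reactants: 1 methyl (E)-3-(4-hydroxy-3-methoxyphenyl)prop-2-enoate (methyl ferulate)
Product: 2 methyl (E)-3-[4-(tert-butyldimethylsilyloxy)-3-methoxyphenyl]prop-2-enoate
Conditions: TBSCl (1.2 equiv), imidazole (2.5 equiv), DMF, rt
Reagents that add atoms: tert-butyldimethylsilyl chloride, CC(C)(C)[Si](C)(C)Cl
Why: Silylation of a phenol with a silyl chloride and imidazole; it removes the acidic proton that would destroy the Lewis acid of step 5, and no stereocentre is involved.

Step 2
Reactants: 3 3-hydroxy-4,5-dimethoxybenzaldehyde; 4 ethyl (triphenylphosphoranylidene)acetate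
Product: 5 ethyl (E)-3-(3-hydroxy-4,5-dimethoxyphenyl)prop-2-enoate
Conditions: toluene, 90 °C
Reagents that add atoms: none
Why: Wittig reaction; the stabilised ylide tolerates the free phenol and gives the (E)-enoate selectively, which forms C5=C6, and any (Z)-isomer is removed here.

Step 3
Reactants: 5 ethyl (E)-3-(3-hydroxy-4,5-dimethoxyphenyl)prop-2-enoate
Product: 6 (E)-3-(3-hydroxy-4,5-dimethoxyphenyl)prop-2-en-1-ol
Conditions: iBu2AlH (3.5 equiv), CH2Cl2, −78 → 0 °C; aq. Rochelle salt
Reagents that add atoms: none
Why: Aluminium hydride 1,2-reduction of an α,β-unsaturated ester to the allylic alcohol (C4); the first equivalent of hydride is consumed by the phenol and the (E)-alkene is untouched.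

Step 4
Reactants: 6 (E)-3-(3-hydroxy-4,5-dimethoxyphenyl)prop-2-en-1-ol
Product: 7 tert-butyl{[(E)-3-[3-(tert-butyldimethylsilyloxy)-4,5-dimethoxyphenyl]prop-2-en-1-yl]oxy}dimethylsilane
Conditions: TBSCl (2.5 equiv), imidazole (5 equiv), DMF, 0 °C → rt
Reagents that add atoms: tert-butyldimethylsilyl chloride, CC(C)(C)[Si](C)(C)Cl
Why: Silylation of phenol and primary alcohol in one operation; the bulky silyl group makes O3 a poor Lewis base, so the alkene partner does not sequester the catalyst of step 5.

Step 5
Reactants: 2 methyl (E)-3-[4-(tert-butyldimethylsilyloxy)-3-methoxyphenyl]prop-2-enoate; 7 tert-butyl{[(E)-3-[3-(tert-butyldimethylsilyloxy)-4,5-dimethoxyphenyl]prop-2-en-1-yl]oxy}dimethylsilane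
Product: 8 methyl (1R,2S,3S,4R)-2-[4-(tert-butyldimethylsilyloxy)-3-methoxyphenyl]-3-[3-(tert-butyldimethylsilyloxy)-4,5-dimethoxyphenyl]-4-[(tert-butyldimethylsilyloxy)methyl]cyclobutane-1-carboxylate (all-trans; ring carbons 1, 2, 3, 4 are C1, C2, C6, C5)
Conditions: (S)-3,3-diphenyl-1-(o-tolyl)tetrahydro-1H,3H-pyrrolo[1,2-c][1,3,2]oxazaborole·AlBr3 (25 mol%), Ir(ppy)3 [tris(2-phenylpyridinato)iridium] (1 mol%), 7 (3 equiv, excess recovered), CH2Cl2, −78 °C, 450 nm LED
Reagents that add atoms: none
Why: Triplet energy transfer from the excited trivalent iridium sensitiser to Lewis-acid-bound 2, whose triplet energy the boron Lewis acid lowers below that of free 2 and of 7, gives a twisted triplet that behaves as a 1,2-diradical. Its α-carbon C1 adds to C5 of 7 to give a triplet 1,4-diradical with both spins benzylic (C2 and C6); after intersystem crossing these combine to form the temporary C2–C6 bond, so the cyclobutane closes by radical–radical recombination of a 1,4-diradical, not by a concerted addition. The closest known reaction type is the chiral-oxazaborolidine-catalysed, triplet-sensitised crossed [2+2] photocycloaddition of cinnamate esters with terminal styrenes; the β-substituted partner 7 is an extension of scope. C1 is set by the catalyst, which shields one face of the coordinated ester so that C5 bonds to the Si face of C1. C5 is set relative to C1 in the same bond-forming event; the diradical that would place C8 and C4 cis closes slowly and is expected to revert to the alkenes, so the trans isomer should accumulate. C2 and C6 are set on ring closure, trans to their neighbours after rotation of the benzylic radicals, and both are erased in step 7, so their epimers could be carried forward. Head-to-head regiochemistry follows because only that orientation leaves two benzylic radicals. Cross-coupling is favoured by exciting only bound 2 in the presence of excess 7.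

Step 6
Reactants: 8 methyl (1R,2S,3S,4R)-2-[4-(tert-butyldimethylsilyloxy)-3-methoxyphenyl]-3-[3-(tert-butyldimethylsilyloxy)-4,5-dimethoxyphenyl]-4-[(tert-butyldimethylsilyloxy)methyl]cyclobutane-1-carboxylate
Product: 10 {(1R,2S,3S,4R)-2-[4-(tert-butyldimethylsilyloxy)-3-methoxyphenyl]-3-[3-(tert-butyldimethylsilyloxy)-4,5-dimethoxyphenyl]-4-(hydroxymethyl)cyclobutyl}methanol, via tris-silyl alcohol 9 (not isolated)
Conditions: iBu2AlH (2.5 equiv), CH2Cl2, −78 °C; MeOH; then HCl (1% in MeOH), 0 °C → rt
Reagents that add atoms: none
Why: Ester reduction by iBu2AlH gives the C8 alcohol 9; acid-catalysed methanolysis then cleaves the primary alkyl silyl ether much faster than the two aryl silyl ethers and frees O3–H; no stereocentre is touched.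

Step 7
Reactants: 10 {(1R,2S,3S,4R)-2-[4-(tert-butyldimethylsilyloxy)-3-methoxyphenyl]-3-[3-(tert-butyldimethylsilyloxy)-4,5-dimethoxyphenyl]-4-(hydroxymethyl)cyclobutyl}methanol
Product: 11 (1R,2S,5R,6S)-2-[4-(tert-butyldimethylsilyloxy)-3-methoxyphenyl]-6-[3-(tert-butyldimethylsilyloxy)-4,5-dimethoxyphenyl]-3,7-dioxabicyclo[3.3.0]octane
Conditions: undivided cell, reticulated vitreous carbon anode, Pt cathode, controlled potential at the first anodic wave (about 2 F/mol), Bu4NOTf (0.1 M), 2,6-lutidine (3 equiv), CH2Cl2–(CF3)2CHOH 9:1, 0 °C
Reagents that add atoms: none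
Why: Proposed new method: one-electron oxidation of an aryl ring gives a radical cation whose hole is shared with the strained, doubly benzylic C2–C6 σ bond; this bond breaks as O3 captures the cationic C2 in a 5-exo closure (ring A), the benzylic radical left at C6 is oxidised at the same potential and captured by O7 (ring B), and O7 cannot reach C2 nor O3 reach C6 except through an oxetane; each aryl group should take the exo position because the tetrahydrofuran transition state with the aryl trans to the neighbouring ring substituent (C8 at C1, C4 at C5) is the less crowded, while C1 and C5 are untouched and their trans relation translates into the cis ring fusion; the closest known reaction types are nucleophile-assisted ring opening of arylcyclopropane radical cations, electron-transfer cleavage of 1,2-diarylcyclobutanes to 1,4-radical cations, and the closure of β–β-linked bis(quinone methides) to furofurans in oxidative phenol coupling.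

Step 8
Reactants: 11 (1R,2S,5R,6S)-2-[4-(tert-butyldimethylsilyloxy)-3-methoxyphenyl]-6-[3-(tert-butyldimethylsilyloxy)-4,5-dimethoxyphenyl]-3,7-dioxabicyclo[3.3.0]octane
Product: 12 (1R,2S,5R,6S)-2-(4-hydroxy-3-methoxyphenyl)-6-(3-hydroxy-4,5-dimethoxyphenyl)-3,7-dioxabicyclo[3.3.0]octane (CNP0324902.1)
Conditions: Bu4NF (2.4 equiv), AcOH (2.4 equiv), THF, 0 °C
Reagents that add atoms: none
Why: Fluoride cleavage of the two aryl silyl ethers; acetic acid buffers the phenoxides so the electron-rich phenols are not exposed to base and air, and the benzylic ethers and all four stereocentres are inert to these conditions.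

## Compound list

1 | methyl (E)-3-(4-hydroxy-3-methoxyphenyl)prop-2-enoate | COC(=O)/C=C/c1ccc(O)c(OC)c1 | starting material
2 | methyl (E)-3-[4-(tert-butyldimethylsilyloxy)-3-methoxyphenyl]prop-2-enoate | COC(=O)/C=C/c1ccc(O[Si](C)(C)C(C)(C)C)c(OC)c1 | intermediate
3 | 3-hydroxy-4,5-dimethoxybenzaldehyde | COc1cc(C=O)cc(O)c1OC | starting material
4 | ethyl (triphenylphosphoranylidene)acetate | CCOC(=O)C=P(c1ccccc1)(c1ccccc1)c1ccccc1 | starting material
5 | ethyl (E)-3-(3-hydroxy-4,5-dimethoxyphenyl)prop-2-enoate | CCOC(=O)/C=C/c1cc(O)c(OC)c(OC)c1 | intermediate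
6 | (E)-3-(3-hydroxy-4,5-dimethoxyphenyl)prop-2-en-1-ol | OC/C=C/c1cc(O)c(OC)c(OC)c1 | intermediate
7 | tert-butyl{[(E)-3-[3-(tert-butyldimethylsilyloxy)-4,5-dimethoxyphenyl]prop-2-en-1-yl]oxy}dimethylsilane | CC(C)(C)[Si](C)(C)OC/C=C/c1cc(O[Si](C)(C)C(C)(C)C)c(OC)c(OC)c1 | intermediate
8 | methyl (1R,2S,3S,4R)-2-[4-(tert-butyldimethylsilyloxy)-3-methoxyphenyl]-3-[3-(tert-butyldimethylsilyloxy)-4,5-dimethoxyphenyl]-4-[(tert-butyldimethylsilyloxy)methyl]cyclobutane-1-carboxylate | COc1cc([C@H]2[C@H](c3cc(O[Si](C)(C)C(C)(C)C)c(OC)c(OC)c3)[C@@H](CO[Si](C)(C)C(C)(C)C)[C@@H]2C(=O)OC)ccc1O[Si](C)(C)C(C)(C)C | intermediate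
9 | {(1R,2S,3S,4R)-2-[4-(tert-butyldimethylsilyloxy)-3-methoxyphenyl]-3-[3-(tert-butyldimethylsilyloxy)-4,5-dimethoxyphenyl]-4-[(tert-butyldimethylsilyloxy)methyl]cyclobutyl}methanol (not isolated) | COc1cc([C@H]2[C@H](c3cc(O[Si](C)(C)C(C)(C)C)c(OC)c(OC)c3)[C@@H](CO[Si](C)(C)C(C)(C)C)[C@@H]2CO)ccc1O[Si](C)(C)C(C)(C)C | intermediate
10 | {(1R,2S,3S,4R)-2-[4-(tert-butyldimethylsilyloxy)-3-methoxyphenyl]-3-[3-(tert-butyldimethylsilyloxy)-4,5-dimethoxyphenyl]-4-(hydroxymethyl)cyclobutyl}methanol | COc1cc([C@H]2[C@H](c3cc(O[Si](C)(C)C(C)(C)C)c(OC)c(OC)c3)[C@@H](CO)[C@@H]2CO)ccc1O[Si](C)(C)C(C)(C)C | intermediate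
11 | (1R,2S,5R,6S)-2-[4-(tert-butyldimethylsilyloxy)-3-methoxyphenyl]-6-[3-(tert-butyldimethylsilyloxy)-4,5-dimethoxyphenyl]-3,7-dioxabicyclo[3.3.0]octane | COc1cc([C@H]2OC[C@H]3[C@@H]2CO[C@@H]3c2cc(O[Si](C)(C)C(C)(C)C)c(OC)c(OC)c2)ccc1O[Si](C)(C)C(C)(C)C | intermediate
12 | (1R,2S,5R,6S)-2-(4-hydroxy-3-methoxyphenyl)-6-(3-hydroxy-4,5-dimethoxyphenyl)-3,7-dioxabicyclo[3.3.0]octane | COc1cc([C@H]2OC[C@H]3[C@@H]2CO[C@@H]3c2cc(O)c(OC)c(OC)c2)ccc1O | target

## Step count and least certain steps

Total: 8 steps. Longest linear sequence: 7 steps (steps 2 to 8, from 3).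

**Step 7 (proposed new method).** The most likely failure is cycloreversion: once C2–C6 has broken, the open radical cation can also break C1–C5 before O3 captures C2, which would return two cinnamyl alcohols or, on recombination, scramble C1 and C5. Further risks are:
- capture of the C2 cation by the ArB ring (six-membered Friedel–Crafts closure) instead of by O3;
- further oxidation of 11 at the anode, since its rings are as electron-rich as those of 10;
- acid-promoted epimerisation at C2 or C6 if the buffer is exhausted.

Fallback, established chemistry without a cyclobutane; it sets out from 3 and comes back at 11. 3 is silylated (TBSCl, imidazole) to 3-(tert-butyldimethylsilyloxy)-4,5-dimethoxybenzaldehyde F1, which propane-1,3-dithiol and MgBr2·OEt2 convert into the aryl dithiane F2. Its lithium derivative (n-BuLi, THF, −78 °C) is added to butenolide A2 anti to the menthyloxy group, and the lactone enolate is trapped with the catalogue aldehyde 4-(tert-butyldimethylsilyloxy)-3-methoxybenzaldehyde F3 to give the trans,trans-disubstituted menthyloxy lactone F4 as a pair of carbinol epimers. MeI and CaCO3 in aqueous MeCN unmask the keto lactone F5. LiAlH4 reduces ketone, lactone and acetal carbon, with release of the auxiliary, to the (2R,3R)-tetraol F6. A catalytic amount of camphorsulfonic acid in CH2Cl2 at 0 °C then closes rings A and B through the two benzylic cations to give 11. Each operation is a known reaction type in lignan synthesis, and C1 and C5 come from the auxiliary, not from a photochemical step.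

**Step 5 (key step).** The most likely failure is unproductive decay of the bound triplet: E/Z isomerisation of 2 may be faster than addition to the hindered, disubstituted C5 of 7, leaving homodimerisation of 2 as the main outlet. Sensitisation of unbound 2 would add a racemic background, and formation of the C1/C5-cis diradical would lower the yield of usable material.

Fallback; it sets out from 2 and 7 and comes back at 8. The cycloaddition is run without the chiral catalyst (Ir(ppy)3 with stoichiometric BF3·OEt2, or direct irradiation through Pyrex, with 7 as co-solvent), so no turnover of a chiral Lewis acid is needed. This gives racemic material, that is, 8 together with its mirror image, the (1S,2R,3R,4S)-cyclobutane ester F7. Preparative chromatography on a chiral stationary phase separates the two and returns 8. The absolute configuration then comes from resolution instead of catalyst control, while the bonds formed are the same.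

**Step 6.** The most likely failure is loss of selectivity in the acid methanolysis: partial cleavage of one or both aryl silyl ethers, or slow cleavage of the primary silyl ether, which sits on a carbon flanked by ring substituents.

Fallback; it sets out from 9, isolated after an ordinary work-up of the reduction, and comes back at 10. All three silyl groups are removed with Bu4NF to give the phenolic diol F8, and the two phenols alone are silylated again as their phenoxides (NaH, 2.0 equiv, THF–DMF, 0 °C; TBSCl, 2.0 equiv). Selectivity then rests on the acidity difference between phenol and alcohol, not on relative rates of silyl ether cleavage.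

## Further compounds

F1 | step 7 | 3-(tert-butyldimethylsilyloxy)-4,5-dimethoxybenzaldehyde | COc1cc(C=O)cc(O[Si](C)(C)C(C)(C)C)c1OC
F2 | step 7 | 2-[3-(tert-butyldimethylsilyloxy)-4,5-dimethoxyphenyl]-1,3-dithiane | COc1cc(C2SCCCS2)cc(O[Si](C)(C)C(C)(C)C)c1OC
F3 | step 7 | 4-(tert-butyldimethylsilyloxy)-3-methoxybenzaldehyde | COc1cc(C=O)ccc1O[Si](C)(C)C(C)(C)C
F4 | step 7 | (3S,4R,5R)-3-{[4-(tert-butyldimethylsilyloxy)-3-methoxyphenyl](hydroxy)methyl}-4-{2-[3-(tert-butyldimethylsilyloxy)-4,5-dimethoxyphenyl]-1,3-dithian-2-yl}-5-{[(1R,2S,5R)-2-isopropyl-5-methylcyclohexyl]oxy}oxolan-2-one (carbinol epimers) | COc1cc(C(O)[C@H]2C(=O)O[C@@H](O[C@@H]3C[C@H](C)CC[C@H]3C(C)C)[C@@H]2C2(SCCCS2)c2cc(O[Si](C)(C)C(C)(C)C)c(OC)c(OC)c2)ccc1O[Si](C)(C)C(C)(C)C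
F5 | step 7 | (3S,4R,5R)-4-[3-(tert-butyldimethylsilyloxy)-4,5-dimethoxybenzoyl]-3-{[4-(tert-butyldimethylsilyloxy)-3-methoxyphenyl](hydroxy)methyl}-5-{[(1R,2S,5R)-2-isopropyl-5-methylcyclohexyl]oxy}oxolan-2-one (carbinol epimers) | COc1cc(C(O)[C@H]2C(=O)O[C@@H](O[C@@H]3C[C@H](C)CC[C@H]3C(C)C)[C@@H]2C(=O)c2cc(O[Si](C)(C)C(C)(C)C)c(OC)c(OC)c2)ccc1O[Si](C)(C)C(C)(C)C
F6 | step 7 | (2R,3R)-2-{[4-(tert-butyldimethylsilyloxy)-3-methoxyphenyl](hydroxy)methyl}-3-{[3-(tert-butyldimethylsilyloxy)-4,5-dimethoxyphenyl](hydroxy)methyl}butane-1,4-diol (carbinol epimers) | COc1cc(C(O)[C@@H](CO)[C@H](CO)C(O)c2cc(O[Si](C)(C)C(C)(C)C)c(OC)c(OC)c2)ccc1O[Si](C)(C)C(C)(C)C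
F7 | step 5 | methyl (1S,2R,3R,4S)-2-[4-(tert-butyldimethylsilyloxy)-3-methoxyphenyl]-3-[3-(tert-butyldimethylsilyloxy)-4,5-dimethoxyphenyl]-4-[(tert-butyldimethylsilyloxy)methyl]cyclobutane-1-carboxylate | COc1cc([C@@H]2[C@@H](c3cc(O[Si](C)(C)C(C)(C)C)c(OC)c(OC)c3)[C@H](CO[Si](C)(C)C(C)(C)C)[C@H]2C(=O)OC)ccc1O[Si](C)(C)C(C)(C)C
F8 | step 6 | {(1R,2S,3S,4R)-2-(4-hydroxy-3-methoxyphenyl)-3-(3-hydroxy-4,5-dimethoxyphenyl)-4-(hydroxymethyl)cyclobutyl}methanol | COc1cc([C@H]2[C@H](c3cc(O)c(OC)c(OC)c3)[C@@H](CO)[C@@H]2CO)ccc1O
A1 | alternative 1 | (3S,4R,5R)-3-{(S)-[4-(benzyloxy)-3-methoxyphenyl](hydroxy)methyl}-4-{2-[3-(benzyloxy)-4,5-dimethoxyphenyl]-1,3-dithian-2-yl}-5-{[(1R,2S,5R)-2-isopropyl-5-methylcyclohexyl]oxy}oxolan-2-one | COc1cc([C@@H](O)[C@H]2C(=O)O[C@@H](O[C@@H]3C[C@H](C)CC[C@H]3C(C)C)[C@@H]2C2(SCCCS2)c2cc(OCc3ccccc3)c(OC)c(OC)c2)ccc1OCc1ccccc1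
A2 | alternative 1 | (5R)-5-{[(1R,2S,5R)-2-isopropyl-5-methylcyclohexyl]oxy}furan-2(5H)-one | O=C1C=C[C@H](O[C@@H]2C[C@H](C)CC[C@H]2C(C)C)O1
A3 | alternative 1 | 2-[3-(benzyloxy)-4,5-dimethoxyphenyl]-1,3-dithiane | COc1cc(C2SCCCS2)cc(OCc2ccccc2)c1OC
A4 | alternative 1 | 4-(benzyloxy)-3-methoxybenzaldehyde | COc1cc(C=O)ccc1OCc1ccccc1
A5 | alternative 2 | (1R,5R,6S)-6-[3-(tert-butyldimethylsilyloxy)-4,5-dimethoxyphenyl]-3,7-dioxabicyclo[3.3.0]octan-2-one | O=C1OC[C@H]2[C@@H]1CO[C@@H]2c1cc(O[Si](C)(C)C(C)(C)C)c(OC)c(OC)c1
A6 | alternative 2 | (1S,5R,6R)-6-[3-(tert-butyldimethylsilyloxy)-4,5-dimethoxyphenyl]-3-oxabicyclo[3.1.0]hexan-2-one | O=C1OC[C@H]2[C@@H]1[C@@H]2c1cc(O[Si](C)(C)C(C)(C)C)c(OC)c(OC)c1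
A7 | alternative 2 | formaldehyde | C=O
A8 | alternative 3 | (1S,2S,5S,6S)-2-[4-(tert-butyldimethylsilyloxy)-3-methoxyphenyl]-6-[3-(tert-butyldimethylsilyloxy)-4,5-dimethoxyphenyl]-3,7-dioxabicyclo[3.3.0]octane-4,8-dione | COc1cc([C@H]2OC(=O)[C@H]3[C@@H]2C(=O)O[C@@H]3c2cc(O[Si](C)(C)C(C)(C)C)c(OC)c(OC)c2)ccc1O[Si](C)(C)C(C)(C)C
A9 | alternative 3 | (4S,8S)-4-[4-(tert-butyldimethylsilyloxy)-3-methoxyphenyl]-8-[3-(tert-butyldimethylsilyloxy)-4,5-dimethoxyphenyl]-1,5-dioxocane-2,6-dione | COc1cc([C@@H]2CC(=O)O[C@H](c3cc(O[Si](C)(C)C(C)(C)C)c(OC)c(OC)c3)CC(=O)O2)ccc1O[Si](C)(C)C(C)(C)C
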